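I decided to follow X rather than D, to see what stopped Q while, in the winter readings at 25.0 min, L and Q together held 24.0 % of the D charged.

all flasks: D 10 mM

| flask | G | X | remark | time |
|---|---|---|---|---|
| winter | 20 mM | 20 mM | the very flask that is asked about, followed so far |  |
| flask | 20.0 mM | 20.0 mM |  | 80 min |

winter run (percent of the D charged)

| time / min | L / % | Q / % |
|---|---|---|
| 2.00 | 9.1 | 12.5 |
| 4.00 | 5.5 | 16.4 |
| 10.0 | 3.1 | 20.5 |
| 25.0 | 2.8 | 21.2 |

(standard deviation of a reading: 0.5 percentage points)

1. why nothing more happens at 80 min, or that something still does (forward and back rates have come level / it is still moving / all of D has reacted)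
2. L at 80 min, in percent of the D charged
3. Q at 80 min, in percent of the D charged

- the numbers in the tables scatter with a standard deviation of 0.5 percentage points
- the reaction counts as stopped when no species that holds the D changes by six tenths of a point or more over the second half of the time

I turned the question round. If D were to end up all reacted through Q, which I took to use one X per D, Q would need 10 mM of the 20.0 mM of X. At 25.0 min the winter reading of Q stood at 2.12 mM, and between 10.0 min and 25.0 min it had moved only from 20.5 % to 21.2 %. So I supposed that X was being lost elsewhere, most likely to G, charged at 20.0 mM, and I took the whole 20 mM of X as consumed by 25.0 min; that was my assumption, not a reading. Dividing the rate of Q by the rate of that other loss removes time, and the amounts at that reading then give the split: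

σ = Q made / X lost elsewhere = 2.12 mM / (20 mM − 2.12 mM) = 0.119

This σ, the mM of Q made per mM of X lost elsewhere, is a selectivity factor, here read from a scattered reading. Turning all the D into Q from this charge of X needs σ of at least 1.00, and this flask stood about 8.40 times below that, so I expected Q to stay near its reading.

The forecast said forward and back rates have come level, with L 2.8 % and Q 21.5 %, reasoning that “the L-to-Q step has reached a balance”. I placed the stop in X instead.

The simulation gave forward and back rates have come level, with L 1.54 % and Q 21.4 %.

    D + G ⇌ L (K = 50.0 M⁻¹, k = 7.30 M⁻¹ s⁻¹)
    X + G → Z (k = 3.00 M⁻¹ s⁻¹)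
    D + X → Q (k = 0.210 M⁻¹ s⁻¹)
    2 G → J (k = 0.140 M⁻¹ s⁻¹)

At 80.0 min this flask held X at 0 % and Z at 17.9 mM, so σ came to 0.120. The neighbouring flask was charged with 40 mM of D, with the charges of G and X unchanged. In the scheme the rate of Q carries D as a factor and the rate of Z does not, so I scaled σ by the charge of D, an approximation that treats G as it stood in this flask:

σ′ = 0.119 × 40 mM / 10 mM = 0.474

Q = 20.0 mM × σ′ / (σ′ + 1) = 6.43 mM, which is 16.1 % of its D

The neighbouring flask ended with X at 0 %, Z at 13.7 mM and Q at 15.8 %.

(Readings and results were generated by integration with made-up constants, noise included.)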